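**Retrosynthetic overview**

1. Feature used: in the coumarin benzo ring (C4a, C5, C6, C7, C8, C8a) the aryl-bearing C8 lies between two oxygenated carbons (C7–OH and C8a–O1), and the only carbon substituent (C4, on C4a) is para to C7–O. This is the pattern left when a 3-aryl-4-methoxy-2-pyrone-5-carboxylate takes up a ketene acetal and gives off CO2.
2. Target 29 ⇐ tetramethyl ether 28 (BBr3) ⇐ flavone pyranone ring by Baker–Venkataraman chemistry from acetophenone 24 and 4-methoxybenzoyl chloride ⇐ C-acetylation of phenol 22.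
3. Coumarin lactone ring of 22 ⇐ salicylaldehyde 18 + Ph3P=CHCO2Et ⇐ benzoate 15 (ester to aldehyde; BCl3 frees the chelated phenol and removes the benzyl group).
4. Key disconnection: benzo ring of 15 ⇐ 2-pyrone 11 + 1,1-dimethoxyethene (coumarin bonds C5–C6 and C7–C8; loss of CO2 and MeOH); 11 ⇐ aryl-3-oxoglutarate 7 + HC(OMe)3 ⇐ arylacetate 5 + methyl malonyl chloride ⇐ aldehyde 1.
5. Ring order: phloroglucinol ring (bought) → 2-pyrone → coumarin benzo ring → coumarin lactone ring → flavone pyranone ring (ring B bought).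

Key step: step 7

Remark on the chemistry (assumption): the target SMILES has no stereodescriptor, so the hindered biaryl axis (coumarin C8–flavone C6) is left uncontrolled; compounds 24 and 26 to 29 would be racemic about it if it is configurationally stable.

**Route**

Step 1
Reactants: 1 4-hydroxy-2,6-dimethoxybenzaldehyde
Product: 2 4-(benzyloxy)-2,6-dimethoxybenzaldehyde
Conditions: BnBr, K2CO3, DMF, 60 °C
Reagents that add atoms: benzyl bromide, BrCc1ccccc1
Why: Williamson etherification of the single phenol; the benzyl ether marks the oxygen that later becomes O1 of the flavone and keeps it distinct from the two methyl ethers.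

Step 2
Reactants: 2 4-(benzyloxy)-2,6-dimethoxybenzaldehyde; 3 methyl (methylsulfanyl)methyl sulfoxide (FAMSO)
Product: 4 5-(benzyloxy)-2-[2-(methanesulfinyl)-2-(methylsulfanyl)ethenyl]-1,3-dimethoxybenzene
Conditions: BnMe3N+ OH− (Triton B, 40% in MeOH), THF, reflux
Reagents that add atoms: none
Why: Knoevenagel-type condensation of the sulfinyl-stabilised carbanion with the aldehyde and loss of water gives the ketene dithioacetal S-oxide; its alkene geometry does not matter because both alkene carbons are transformed in step 3.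

Step 3
Reactants: 4 5-(benzyloxy)-2-[2-(methanesulfinyl)-2-(methylsulfanyl)ethenyl]-1,3-dimethoxybenzene
Product: 5 methyl [4-(benzyloxy)-2,6-dimethoxyphenyl]acetate
Conditions: HCl, MeOH, rt
Reagents that add atoms: methanol, CO
Why: Acid methanolysis of the ketene dithioacetal S-oxide (protonation at the benzylic carbon, capture of the thionium ion by methanol, Pummerer-type loss of the sulfur groups as dimethyl disulfide) gives the one-carbon-homologated arylacetic ester; benzyl and methyl aryl ethers are stable to HCl in methanol.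

Step 4
Reactants: 5 methyl [4-(benzyloxy)-2,6-dimethoxyphenyl]acetate; 6 methyl 3-chloro-3-oxopropanoate (methyl malonyl chloride)
Product: 7 dimethyl 2-[4-(benzyloxy)-2,6-dimethoxyphenyl]-3-oxopentanedioate
Conditions: LiN(SiMe3)2 (2.1 equiv), THF, −78 °C; then 6, −78 → −30 °C; aq. NH4Cl
Reagents that add atoms: none
Why: Claisen-type C-acylation of the preformed lithium ester enolate by the acid chloride; the second equivalent of amide base takes up the acidic proton of the 1,3-dicarbonyl product, and any (methoxycarbonyl)ketene formed from 6 acylates the enolate to the same product.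

Step 5
Reactants: 7 dimethyl 2-[4-(benzyloxy)-2,6-dimethoxyphenyl]-3-oxopentanedioate; 8 trimethyl orthoformate
Product: 10 methyl 3-[4-(benzyloxy)-2,6-dimethoxyphenyl]-4-hydroxy-2-oxo-2H-pyran-5-carboxylate, via methoxymethylidene diester 9 (not isolated)
Conditions: Ac2O, 120 °C; evaporate; then 2 M HCl, THF, 50 °C
Reagents that add atoms: water, O
Why: Orthoformate–acetic anhydride alkoxymethylenation can only occur at C4, the one carbon with two hydrogens between two carbonyl groups, and aqueous acid then hydrolyses the enol ether of 9 so that the hydroxymethylene oxygen lactonises onto the ester of the aryl-bearing carbon (6-exo-trig acyl substitution, loss of methanol) to give the 4-hydroxy-2-pyrone.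

Step 6
Reactants: 10 methyl 3-[4-(benzyloxy)-2,6-dimethoxyphenyl]-4-hydroxy-2-oxo-2H-pyran-5-carboxylate
Product: 11 methyl 3-[4-(benzyloxy)-2,6-dimethoxyphenyl]-4-methoxy-2-oxo-2H-pyran-5-carboxylate
Conditions: Me2SO4, K2CO3, acetone, reflux
Reagents that add atoms: dimethyl sulfate, COS(=O)(=O)OC
Why: O-Methylation of the ambident 4-hydroxy-2-pyrone anion with the hard electrophile dimethyl sulfate should go to O4 and keep the lactone, as is usual for 4-hydroxy-2-pyrones and 4-hydroxycoumarins; C3 is blocked by the aryl group.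

Step 7
Reactants: 11 methyl 3-[4-(benzyloxy)-2,6-dimethoxyphenyl]-4-methoxy-2-oxo-2H-pyran-5-carboxylate; 12 1,1-dimethoxyethene
Product: 15 methyl 3-[4-(benzyloxy)-2,6-dimethoxyphenyl]-2,4-dimethoxybenzoate, via bridged lactone adduct 13 (not isolated), via cyclohexadiene acetal 14 (not isolated)
Conditions: 12 (5 equiv), toluene, 120 °C, sealed tube
Reagents that add atoms: none
Why: The nucleophilic CH2 terminus of the ketene acetal attacks pyrone C6 (the beta carbon of the C5 acrylate and the vinylogous terminus of the lactone), and the dimethoxy-substituted carbon then bonds to the aryl-bearing C3, an asynchronous inverse-electron-demand Diels–Alder addition that gives the 2-oxabicyclo[2.2.2]octenone 13. Retro-(4+2) extrusion of CO2 from 13 leaves cyclohexa-1,5-diene 14, and 1,2-elimination of methanol (H from the new CH2, OMe from the acetal carbon) makes the benzene ring of 15. The closest known reaction type is the cycloaddition of 2-pyrone-5-carboxylates (coumalates) with ketene acetals, which gives 4-alkoxybenzoates with loss of CO2 and alcohol. The one ring closed is the future coumarin benzo ring, formed by intermolecular (4+2) cycloaddition (new bonds are coumarin C5–C6 and C7–C8) and made aromatic by cycloreversion and elimination; no stereocentre remains, because the two bridgehead centres of racemic 13 become sp2. The selectivity needed is the orientation of the addition, and the C5 ester together with the lactone carbonyl secures it by making unsubstituted C6 the electrophilic terminus, so the oxygen-bearing acetal carbon ends up next to the arylated carbon and the crowded aryl–arene bond is carried in from 11 instead of being made here. The 4-methoxy group and the twisted 3-aryl group will slow the second bond formation, which is why excess ketene acetal and 120 °C are planned.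

Step 8
Reactants: 15 methyl 3-[4-(benzyloxy)-2,6-dimethoxyphenyl]-2,4-dimethoxybenzoate
Product: 16 {3-[4-(benzyloxy)-2,6-dimethoxyphenyl]-2,4-dimethoxyphenyl}methanol
Conditions: LiAlH4, THF, 0 °C
Reagents that add atoms: none
Why: Hydride reduction of the aryl ester to the benzylic alcohol; the methyl and benzyl aryl ethers are inert to LiAlH4.

Step 9
Reactants: 16 {3-[4-(benzyloxy)-2,6-dimethoxyphenyl]-2,4-dimethoxyphenyl}methanol
Product: 17 3-[4-(benzyloxy)-2,6-dimethoxyphenyl]-2,4-dimethoxybenzaldehyde
Conditions: MnO2, CH2Cl2, rt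
Reagents that add atoms: none
Why: MnO2 oxidises the electron-rich benzylic alcohol to the aldehyde and stops there.

Step 10
Reactants: 17 3-[4-(benzyloxy)-2,6-dimethoxyphenyl]-2,4-dimethoxybenzaldehyde
Product: 18 2-hydroxy-3-(4-hydroxy-2,6-dimethoxyphenyl)-4-methoxybenzaldehyde
Conditions: BCl3 (3 equiv), C6HMe5 (4 equiv), CH2Cl2, −78 → 0 °C; then MeOH, H2O
Reagents that add atoms: none
Why: BCl3 bound to the aldehyde oxygen cleaves only the neighbouring C2 methyl ether through a six-membered chelate (ortho-selective Lewis-acid demethylation), and in the same pot it cleaves the benzyl ether at low temperature with pentamethylbenzene trapping the benzyl cation by Friedel–Crafts alkylation; the three non-chelated methyl ethers should survive BCl3 at 0 °C.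

Step 11
Reactants: 18 2-hydroxy-3-(4-hydroxy-2,6-dimethoxyphenyl)-4-methoxybenzaldehyde; 19 ethyl (triphenylphosphoranylidene)acetate
Product: 22 8-(4-hydroxy-2,6-dimethoxyphenyl)-7-methoxy-2H-chromen-2-one, via E-cinnamate ester 20 (not isolated), via Z-cinnamate ester 21 (not isolated)
Conditions: PhNEt2, reflux (about 215 °C)
Reagents that add atoms: none
Why: Wittig olefination of the salicylaldehyde with the stabilised ylide gives cinnamate 20, which at the boiling point of N,N-diethylaniline equilibrates with its Z isomer 21, and this lactonises with loss of ethanol (Wittig coumarin synthesis); the second phenol takes no part.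

Step 12
Reactants: 22 8-(4-hydroxy-2,6-dimethoxyphenyl)-7-methoxy-2H-chromen-2-one
Product: 24 8-(3-acetyl-4-hydroxy-2,6-dimethoxyphenyl)-7-methoxy-2H-chromen-2-one, via difluoroboron chelate 23 (not isolated)
Conditions: AcOH, BF3·OEt2, 90 °C; then MeOH–H2O, reflux
Reagents that add atoms: acetic acid, CC(=O)O
Why: Friedel–Crafts C-acetylation (BF3–acetic acid) at one of the two equivalent free positions of the phloroglucinol ring, each ortho to the hydroxyl and ortho/para to the methoxy groups; the deactivated coumarin ring does not compete, and holding the product as BF2 chelate 23 until hydrolysis prevents a second acylation.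

Step 13
Reactants: 24 8-(3-acetyl-4-hydroxy-2,6-dimethoxyphenyl)-7-methoxy-2H-chromen-2-one; 25 4-methoxybenzoyl chloride
Product: 26 2-acetyl-3,5-dimethoxy-4-(7-methoxy-2-oxo-2H-chromen-8-yl)phenyl 4-methoxybenzoate
Conditions: pyridine, DMAP (cat.), rt → 50 °C
Reagents that add atoms: none
Why: Esterification of the single, hydrogen-bonded phenol with the aroyl chloride under nucleophilic catalysis, the first stage of the Baker–Venkataraman sequence.

Step 14
Reactants: 26 2-acetyl-3,5-dimethoxy-4-(7-methoxy-2-oxo-2H-chromen-8-yl)phenyl 4-methoxybenzoate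
Product: 27 1-[6-hydroxy-2,4-dimethoxy-3-(7-methoxy-2-oxo-2H-chromen-8-yl)phenyl]-3-(4-methoxyphenyl)propane-1,3-dione
Conditions: LiN(SiMe3)2 (3 equiv), THF, −78 → 0 °C; then 1 M HCl
Reagents that add atoms: none
Why: Baker–Venkataraman rearrangement: the methyl ketone enolate attacks the neighbouring aryl ester through a six-membered transition state, an intramolecular Claisen acyl transfer expected to be faster than any attack on the coumarin lactone under a non-nucleophilic amide base.

Step 15
Reactants: 27 1-[6-hydroxy-2,4-dimethoxy-3-(7-methoxy-2-oxo-2H-chromen-8-yl)phenyl]-3-(4-methoxyphenyl)propane-1,3-dione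
Product: 28 5,7-dimethoxy-6-(7-methoxy-2-oxo-2H-chromen-8-yl)-2-(4-methoxyphenyl)-4H-chromen-4-one
Conditions: H2SO4 (cat.), AcOH, 90 °C
Reagents that add atoms: none
Why: Acid-catalysed cyclodehydration of the o-hydroxyaryl 1,3-diketone (6-exo-trig addition of the phenol to the aroyl carbonyl, then loss of water) closes the pyranone ring; only the hydroxyl at the former benzyl ether position is free, so closure can only give the flavone with the coumarin on C6.

Step 16
Reactants: 28 5,7-dimethoxy-6-(7-methoxy-2-oxo-2H-chromen-8-yl)-2-(4-methoxyphenyl)-4H-chromen-4-one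
Product: 29 5,7-dihydroxy-6-(7-hydroxy-2-oxo-2H-chromen-8-yl)-2-(4-hydroxyphenyl)-4H-chromen-4-one (target CNP0223343.0)
Conditions: BBr3 (12 equiv), CH2Cl2, −78 °C → rt; then MeOH, H2O
Reagents that add atoms: none
Why: BBr3 cleaves all four aryl methyl ethers (Lewis acid–bromide SN2 demethylation) while the coumarin lactone and the pyranone survive; staying at or below room temperature should avoid acid-induced opening and reclosure of the 5-hydroxyflavone that would move the coumarin to C8.

**Compound list**

1 | 4-hydroxy-2,6-dimethoxybenzaldehyde | COc1cc(O)cc(OC)c1C=O | starting material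
2 | 4-(benzyloxy)-2,6-dimethoxybenzaldehyde | COc1cc(OCc2ccccc2)cc(OC)c1C=O | intermediate
3 | methyl (methylsulfanyl)methyl sulfoxide (FAMSO; racemic at sulfur) | CSCS(C)=O | starting material
4 | 5-(benzyloxy)-2-[2-(methanesulfinyl)-2-(methylsulfanyl)ethenyl]-1,3-dimethoxybenzene (alkene geometry not controlled; racemic at sulfur) | COc1cc(OCc2ccccc2)cc(OC)c1C=C(SC)S(C)=O | intermediate
5 | methyl [4-(benzyloxy)-2,6-dimethoxyphenyl]acetate | COC(=O)Cc1c(OC)cc(OCc2ccccc2)cc1OC | intermediate
6 | methyl 3-chloro-3-oxopropanoate (methyl malonyl chloride) | COC(=O)CC(Cl)=O | starting material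
7 | dimethyl 2-[4-(benzyloxy)-2,6-dimethoxyphenyl]-3-oxopentanedioate (racemic; enolisable) | COC(=O)CC(=O)C(C(=O)OC)c1c(OC)cc(OCc2ccccc2)cc1OC | intermediate
8 | trimethyl orthoformate | COC(OC)OC | starting material
9 | dimethyl 2-[4-(benzyloxy)-2,6-dimethoxyphenyl]-4-(methoxymethylidene)-3-oxopentanedioate (racemic; alkene geometry not controlled) | COC=C(C(=O)OC)C(=O)C(C(=O)OC)c1c(OC)cc(OCc2ccccc2)cc1OC | intermediate
10 | methyl 3-[4-(benzyloxy)-2,6-dimethoxyphenyl]-4-hydroxy-2-oxo-2H-pyran-5-carboxylate | COC(=O)c1coc(=O)c(-c2c(OC)cc(OCc3ccccc3)cc2OC)c1O | intermediate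
11 | methyl 3-[4-(benzyloxy)-2,6-dimethoxyphenyl]-4-methoxy-2-oxo-2H-pyran-5-carboxylate | COC(=O)c1coc(=O)c(-c2c(OC)cc(OCc3ccccc3)cc2OC)c1OC | intermediate
12 | 1,1-dimethoxyethene | C=C(OC)OC | starting material
13 | methyl 4-[4-(benzyloxy)-2,6-dimethoxyphenyl]-5,8,8-trimethoxy-3-oxo-2-oxabicyclo[2.2.2]oct-5-ene-6-carboxylate (racemic; the two bridgeheads are fixed relative to each other by the bicycle) | O=C1OC2CC(OC)(OC)C1(c3c(OC)cc(OCc4ccccc4)cc3OC)C(OC)=C2C(=O)OC | intermediate
14 | methyl 5-[4-(benzyloxy)-2,6-dimethoxyphenyl]-4,4,6-trimethoxycyclohexa-1,5-diene-1-carboxylate | COC(=O)C1=CCC(OC)(OC)C(c2c(OC)cc(OCc3ccccc3)cc2OC)=C1OC | intermediate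
15 | methyl 3-[4-(benzyloxy)-2,6-dimethoxyphenyl]-2,4-dimethoxybenzoate | COC(=O)c1ccc(OC)c(-c2c(OC)cc(OCc3ccccc3)cc2OC)c1OC | intermediate
16 | {3-[4-(benzyloxy)-2,6-dimethoxyphenyl]-2,4-dimethoxyphenyl}methanol | OCc1ccc(OC)c(-c2c(OC)cc(OCc3ccccc3)cc2OC)c1OC | intermediate
17 | 3-[4-(benzyloxy)-2,6-dimethoxyphenyl]-2,4-dimethoxybenzaldehyde | O=Cc1ccc(OC)c(-c2c(OC)cc(OCc3ccccc3)cc2OC)c1OC | intermediate
18 | 2-hydroxy-3-(4-hydroxy-2,6-dimethoxyphenyl)-4-methoxybenzaldehyde | O=Cc1ccc(OC)c(-c2c(OC)cc(O)cc2OC)c1O | intermediate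
19 | ethyl (triphenylphosphoranylidene)acetate | CCOC(=O)C=P(c1ccccc1)(c1ccccc1)c1ccccc1 | starting material
20 | ethyl (2E)-3-[2-hydroxy-3-(4-hydroxy-2,6-dimethoxyphenyl)-4-methoxyphenyl]prop-2-enoate | CCOC(=O)/C=C/c1ccc(OC)c(-c2c(OC)cc(O)cc2OC)c1O | intermediate
21 | ethyl (2Z)-3-[2-hydroxy-3-(4-hydroxy-2,6-dimethoxyphenyl)-4-methoxyphenyl]prop-2-enoate | CCOC(=O)/C=C\c1ccc(OC)c(-c2c(OC)cc(O)cc2OC)c1O | intermediate
22 | 8-(4-hydroxy-2,6-dimethoxyphenyl)-7-methoxy-2H-chromen-2-one | O=c1ccc2ccc(OC)c(-c3c(OC)cc(O)cc3OC)c2o1 | intermediate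
23 | difluoroboron chelate of 24 (BF2 bridging the phenolic oxygen and the acetyl oxygen; axis not controlled) | CC1=[O+][B-](F)(F)Oc2cc(OC)c(-c3c(OC)ccc4ccc(=O)oc34)c(OC)c12 | intermediate
24 | 8-(3-acetyl-4-hydroxy-2,6-dimethoxyphenyl)-7-methoxy-2H-chromen-2-one (axis not controlled) | CC(=O)c1c(O)cc(OC)c(-c2c(OC)ccc3ccc(=O)oc23)c1OC | intermediate
25 | 4-methoxybenzoyl chloride | COc1ccc(cc1)C(Cl)=O | starting material
26 | 2-acetyl-3,5-dimethoxy-4-(7-methoxy-2-oxo-2H-chromen-8-yl)phenyl 4-methoxybenzoate (axis not controlled) | CC(=O)c1c(OC(=O)c2ccc(OC)cc2)cc(OC)c(-c2c(OC)ccc3ccc(=O)oc23)c1OC | intermediate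
27 | 1-[6-hydroxy-2,4-dimethoxy-3-(7-methoxy-2-oxo-2H-chromen-8-yl)phenyl]-3-(4-methoxyphenyl)propane-1,3-dione (axis not controlled) | COc1ccc(cc1)C(=O)CC(=O)c1c(O)cc(OC)c(-c2c(OC)ccc3ccc(=O)oc23)c1OC | intermediate
28 | 5,7-dimethoxy-6-(7-methoxy-2-oxo-2H-chromen-8-yl)-2-(4-methoxyphenyl)-4H-chromen-4-one (axis not controlled) | COc1ccc(cc1)-c1cc(=O)c2c(OC)c(-c3c(OC)ccc4ccc(=O)oc34)c(OC)cc2o1 | intermediate
29 | 5,7-dihydroxy-6-(7-hydroxy-2-oxo-2H-chromen-8-yl)-2-(4-hydroxyphenyl)-4H-chromen-4-one (axis not controlled) | O=c1ccc2ccc(O)c(-c3c(O)cc4oc(-c5ccc(O)cc5)cc(=O)c4c3O)c2o1 | target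

**Step count**

Total steps: 16. Longest linear sequence: 16 steps (1 → 29); all other numbered starting materials are taken as commercial.

**Steps most likely to fail**

Step 7 (key step). The second C–C bond, to the fully substituted aryl-bearing C3, may form too slowly, or the 4-methoxy group may lower the electrophilicity of the diene so far that addition does not start. The zwitterion from attack at C6 would then be diverted by proton transfer or lactone opening, and the ketene acetal would be consumed by oligomerisation.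
Fallback, from 2 back to 17: the biaryl bond would be made by cross-coupling instead of being inherited. Baeyer–Villiger oxidation of aldehyde 2 (mCPBA, CH2Cl2) should give 4-(benzyloxy)-2,6-dimethoxyphenyl formate F1. Methanolysis (K2CO3, MeOH) would give 4-(benzyloxy)-2,6-dimethoxyphenol F2, and Tf2O/pyridine would give 4-(benzyloxy)-2,6-dimethoxyphenyl trifluoromethanesulfonate F3. Miyaura borylation (B2pin2, Pd(dppf)Cl2, KOAc, dioxane, 90 °C) would give 2-[4-(benzyloxy)-2,6-dimethoxyphenyl]-4,4,5,5-tetramethyl-1,3,2-dioxaborolane F4. Its Suzuki–Miyaura coupling (Pd(OAc)2, SPhos, K3PO4, toluene–H2O, 100 °C; a dialkylbiarylphosphine system of the kind used for tetra-ortho-substituted biaryls) with 3-bromo-2,4-dimethoxybenzaldehyde F5 would give aldehyde 17 directly. F5 would be made by Rieche formylation (Cl2CHOMe, TiCl4, CH2Cl2) of commercial 2-bromo-1,3-dimethoxybenzene. The route continues at step 10.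

Step 4. Proton transfer from the acidic CH2 of the acid chloride to the hindered enolate may outrun C-acylation, returning ester 5 and wasting 6 as ketene-derived material; O-acylation of the enolate is a second leak.
Fallback, from 5 back to 7: the roles are reversed so that the electrophile carries the aryl group and the nucleophile is a soft magnesium malonate. Carboxylation of the enolate of 5 (LiN(i-Pr)2, THF, −78 °C; CO2; cold acidification) should give 2-[4-(benzyloxy)-2,6-dimethoxyphenyl]-3-methoxy-3-oxopropanoic acid F6. Activation with 1,1'-carbonyldiimidazole (THF, rt) would give methyl 2-[4-(benzyloxy)-2,6-dimethoxyphenyl]-3-(1H-imidazol-1-yl)-3-oxopropanoate F7. Decarboxylative Claisen condensation with KO2CCH2CO2Me/MgCl2/Et3N (MeCN, rt → 40 °C), the way unsymmetrical 3-oxoglutarates are made from malonic half-esters, would pass through 4-[4-(benzyloxy)-2,6-dimethoxyphenyl]-5-methoxy-2-(methoxycarbonyl)-3,5-dioxopentanoic acid F8 (as its magnesium chelate). This loses CO2 on acidic work-up to give 7.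

Step 2. Carbanion addition to the doubly ortho-substituted, electron-rich aldehyde is reversible and may lie on the side of the reactants, so the condensation could stall.
Fallback, from 2 back to 5: van Leusen reductive cyanation (TosMIC, KOt-Bu, DME, −40 °C; then MeOH, reflux), in which ring closure onto the isocyanide carbon makes the addition irreversible, should give [4-(benzyloxy)-2,6-dimethoxyphenyl]acetonitrile F9. Pinner methanolysis (HCl, MeOH, 0 °C → rt; then H2O) would give ester 5.

**Further compounds**

F1 | step 7 | 4-(benzyloxy)-2,6-dimethoxyphenyl formate | O=COc1c(OC)cc(OCc2ccccc2)cc1OC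
F2 | step 7 | 4-(benzyloxy)-2,6-dimethoxyphenol | Oc1c(OC)cc(OCc2ccccc2)cc1OC
F3 | step 7 | 4-(benzyloxy)-2,6-dimethoxyphenyl trifluoromethanesulfonate | COc1cc(OCc2ccccc2)cc(OC)c1OS(=O)(=O)C(F)(F)F
F4 | step 7 | 2-[4-(benzyloxy)-2,6-dimethoxyphenyl]-4,4,5,5-tetramethyl-1,3,2-dioxaborolane | COc1cc(OCc2ccccc2)cc(OC)c1B1OC(C)(C)C(C)(C)O1
F5 | step 7 | 3-bromo-2,4-dimethoxybenzaldehyde | COc1ccc(C=O)c(OC)c1Br
F6 | step 4 | 2-[4-(benzyloxy)-2,6-dimethoxyphenyl]-3-methoxy-3-oxopropanoic acid (racemic) | COC(=O)C(C(=O)O)c1c(OC)cc(OCc2ccccc2)cc1OC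
F7 | step 4 | methyl 2-[4-(benzyloxy)-2,6-dimethoxyphenyl]-3-(1H-imidazol-1-yl)-3-oxopropanoate (racemic) | COC(=O)C(C(=O)n1ccnc1)c1c(OC)cc(OCc2ccccc2)cc1OC
F8 | step 4 | 4-[4-(benzyloxy)-2,6-dimethoxyphenyl]-5-methoxy-2-(methoxycarbonyl)-3,5-dioxopentanoic acid (stereocentres not controlled) | COC(=O)C(C(=O)O)C(=O)C(C(=O)OC)c1c(OC)cc(OCc2ccccc2)cc1OC
F9 | step 2 | [4-(benzyloxy)-2,6-dimethoxyphenyl]acetonitrile | N#CCc1c(OC)cc(OCc2ccccc2)cc1OC
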